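**Plan**

Retrosynthesis (ring A = 4-hydroxy-3,5-dimethoxyphenyl, ring B = the syringic acid ring, C-α = ketone carbon, C-β = methine carbon, C-γ = CH2OH carbon): cut the C-γ–H bond (alcohol back to aldehyde), then C-β–C-γ (formyl carbon from ethyl formate), then ring A–C-α (arylmagnesium bromide plus N-methoxy-N-methylamide), and last the C-β–O ether bond to ring B (phenol plus chloroacetamide).
Forward: the ring-B phenol, as its tert-butyl ester, is O-alkylated with the C-α/C-β unit, ring A is joined at C-α as a methoxymethyl (MOM)-protected aryl nucleophile, C-γ is added by Claisen formylation, and acid removes both protecting groups; the chain stays acyclic and no ring is formed.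
Feature used: C-β, which carries H and the ring-B aryloxy oxygen, sits between the ketone carbon C-α and C-γ; while C-γ is an aldehyde, C-β is the methine of a 1,3-dicarbonyl unit and racemises through the enol, whereas in the target it is α to a single ketone and holds its configuration.
Stereochemistry: the only stereocentre (C-β, R) is fixed in the last step by a ketoreductase that reduces the formyl group of the (R)-keto aldehyde only while the substrate keeps racemising (dynamic kinetic resolution); no later step can erode it.

Key step: step 7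

Remark: the 2-aryloxy-3-oxopropanals of this route are drawn as keto aldehydes although they should exist mainly as enols, and a ketoreductase with the required preference for the (R)-aldehyde is assumed to be found by screening an enzyme panel.

**Route**

Step 1
Reactants: 1 syringic acid (4-hydroxy-3,5-dimethoxybenzoic acid)
Product: 2 tert-butyl 4-hydroxy-3,5-dimethoxybenzoate
Conditions: Me2NCH(OtBu)2 (4 equiv), toluene, 80 °C
Reagents that add atoms: N,N-dimethylformamide di-tert-butyl acetal, CN(C)C(OC(C)(C)C)OC(C)(C)C
Why: Esterification of a carboxylic acid with a formamide acetal: the acid protonates the acetal and the carboxylate is tert-butylated by the resulting alkoxy-iminium ion, while the much less acidic hindered phenol is left free, as is usual for hydroxybenzoic acids.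

Step 2
Reactants: 2 tert-butyl 4-hydroxy-3,5-dimethoxybenzoate; 3 2-chloro-N-methoxy-N-methylacetamide
Product: 4 tert-butyl 4-{2-[methoxy(methyl)amino]-2-oxoethoxy}-3,5-dimethoxybenzoate
Conditions: K2CO3, NaI (cat.), DMF, 60 °C
Reagents that add atoms: none
Why: Williamson ether synthesis: the potassium phenoxide of 2 displaces halide from the α-halo amide (iodide formed in the flask by Finkelstein exchange) in an SN2 reaction activated by the neighbouring carbonyl group, which the 2,6-dimethoxyphenoxide should still undergo readily.

Step 3
Reactants: 5 4-bromo-2,6-dimethoxyphenol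
Product: 6 5-bromo-1,3-dimethoxy-2-(methoxymethoxy)benzene
Conditions: NaH, THF, 0 °C; MOMCl, 0 °C → rt
Reagents that add atoms: chloromethyl methyl ether, COCCl
Why: Methoxymethyl protection by O-alkylation of the sodium phenoxide with the reactive α-chloro ether; the acetal withstands the organomagnesium and alkoxide reagents of steps 4 and 5 and leaves with acid in step 6.

Step 4
Reactants: 6 5-bromo-1,3-dimethoxy-2-(methoxymethoxy)benzene; 4 tert-butyl 4-{2-[methoxy(methyl)amino]-2-oxoethoxy}-3,5-dimethoxybenzoate
Product: 9 tert-butyl 4-{2-[3,5-dimethoxy-4-(methoxymethoxy)phenyl]-2-oxoethoxy}-3,5-dimethoxybenzoate, via arylmagnesium bromide 7 (not isolated), via bromomagnesium hemiaminal 8 (not isolated)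
Conditions: Mg turnings, I2 (cat.), THF, 65 °C; then 4, THF, 0 °C; sat. aq. NH4Cl
Reagents that add atoms: none
Why: Weinreb ketone synthesis: Mg inserts into the aryl C–Br bond, the arylmagnesium bromide adds to the N-methoxy-N-methylamide, and the five-membered N-methoxy chelate 8 holds the tetrahedral adduct until the quench so that the ketone is not attacked a second time, while the hindered tert-butyl ester on the electron-rich ring B is far less electrophilic than the amide at 0 °C.

Step 5
Reactants: 9 tert-butyl 4-{2-[3,5-dimethoxy-4-(methoxymethoxy)phenyl]-2-oxoethoxy}-3,5-dimethoxybenzoate; 10 ethyl formate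
Product: 12 racemic tert-butyl 4-({1-[3,5-dimethoxy-4-(methoxymethoxy)phenyl]-1,3-dioxopropan-2-yl}oxy)-3,5-dimethoxybenzoate, via potassium enolate 11 (not isolated)
Conditions: KOtBu (2.5 equiv), HCO2Et (5 equiv), THF, 0 °C → rt; then AcOH, H2O, 0 °C
Reagents that add atoms: none
Why: Crossed Claisen condensation (ketone formylation): the α-aryloxy ketone enolate attacks the non-enolisable ethyl formate and the equilibrium is pulled through by deprotonation of the 1,3-dicarbonyl product to enolate 11, so C-β arises as a racemic, configurationally labile centre, and tert-butoxide cannot scramble the tert-butyl ester.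

Step 6
Reactants: 12 racemic tert-butyl 4-({1-[3,5-dimethoxy-4-(methoxymethoxy)phenyl]-1,3-dioxopropan-2-yl}oxy)-3,5-dimethoxybenzoate
Product: 13 racemic 4-{[1-(4-hydroxy-3,5-dimethoxyphenyl)-1,3-dioxopropan-2-yl]oxy}-3,5-dimethoxybenzoic acid
Conditions: TFA/CH2Cl2 (1:1), H2O (5 equiv), 0 °C → rt; evaporation with toluene
Reagents that add atoms: none
Why: Acidolysis of both protecting groups: the aryl methoxymethyl acetal ionises and its oxocarbenium ion is hydrolysed by the added water, the tert-butyl ester fragments through the tert-butyl cation to isobutene, and the enolised 1,3-dicarbonyl unit, the alkyl aryl ether bond and the methyl ethers have no acid-labile bond under these conditions.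

Step 7
Reactants: 13 racemic 4-{[1-(4-hydroxy-3,5-dimethoxyphenyl)-1,3-dioxopropan-2-yl]oxy}-3,5-dimethoxybenzoic acid
Product: 14 4-{[(2R)-3-hydroxy-1-(4-hydroxy-3,5-dimethoxyphenyl)-1-oxopropan-2-yl]oxy}-3,5-dimethoxybenzoic acid
Conditions: ketoreductase (panel hit selective for the (R)-aldehyde), NADP+ (cat.), glucose dehydrogenase, D-glucose, 0.2 M KH2PO4/K2HPO4 buffer pH 6.5, DMSO (10% v/v), 30 °C; then acidification to pH 3, EtOAc, 0 °C
Reagents that add atoms: none
Why: Proposed new method: in the phosphate buffer (a general base, at a pH near the pKa of the 1,3-dicarbonyl unit) 13 should equilibrate rapidly between enol, enolate and the two enantiomeric keto-aldehyde tautomers, and the ketoreductase binds the (R)-keto aldehyde and transfers the hydride of NADPH, regenerated by glucose dehydrogenase and D-glucose, to the formyl carbon C-γ, forming the C-γ–H bond. The closest known reaction type is the ketoreductase, alcohol dehydrogenase or baker's-yeast reduction with dynamic kinetic resolution of α-substituted β-keto esters, α-formyl esters and racemic α-branched aldehydes such as 2-arylpropanals; a 2-aryloxy-3-aryl-3-oxopropanal has not been shown as a substrate. No ring closes and no skeletal bond forms. The only stereocentre, C-β, is not created by the hydride transfer (C-γ becomes CH2) but selected by the chiral active site, which accepts one enantiomer of the racemising substrate; because the order OAr > C(=O)Ar > CHO or CH2OH > H holds before and after, the (R)-aldehyde gives the (R)-alcohol 14. The step needs enantiomer discrimination (to be secured by enzyme screening or engineering), racemisation faster than reduction (secured by the acidity of the C-β–H bond between the C-α and C-γ carbonyl groups) and reduction of the aldehyde only (secured by the much higher electrophilicity of the formyl group compared with the conjugated, electron-rich ring-A aryl ketone). Product 14 has lost the second carbonyl group, is many orders of magnitude less acidic at C-β, and should therefore keep its configuration in the buffer and in the cold acidic extraction.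

**Compound list**

1 | syringic acid (4-hydroxy-3,5-dimethoxybenzoic acid) | COc1cc(C(=O)O)cc(OC)c1O | starting material
2 | tert-butyl 4-hydroxy-3,5-dimethoxybenzoate | COc1cc(C(=O)OC(C)(C)C)cc(OC)c1O | intermediate
3 | 2-chloro-N-methoxy-N-methylacetamide | CON(C)C(=O)CCl | starting material
4 | tert-butyl 4-{2-[methoxy(methyl)amino]-2-oxoethoxy}-3,5-dimethoxybenzoate | CON(C)C(=O)COc1c(OC)cc(cc1OC)C(=O)OC(C)(C)C | intermediate
5 | 4-bromo-2,6-dimethoxyphenol | COc1cc(Br)cc(OC)c1O | starting material
6 | 5-bromo-1,3-dimethoxy-2-(methoxymethoxy)benzene | COCOc1c(OC)cc(Br)cc1OC | intermediate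
7 | [3,5-dimethoxy-4-(methoxymethoxy)phenyl]magnesium bromide (formed and consumed in step 4) | COCOc1c(OC)cc([Mg]Br)cc1OC | intermediate
8 | bromomagnesium 2-[4-(tert-butoxycarbonyl)-2,6-dimethoxyphenoxy]-1-[3,5-dimethoxy-4-(methoxymethoxy)phenyl]-1-[methoxy(methyl)amino]ethan-1-olate, racemic chelated tetrahedral adduct (formed and consumed in step 4) | COCOc1c(OC)cc(cc1OC)C(O[Mg]Br)(N(C)OC)COc1c(OC)cc(cc1OC)C(=O)OC(C)(C)C | intermediate
9 | tert-butyl 4-{2-[3,5-dimethoxy-4-(methoxymethoxy)phenyl]-2-oxoethoxy}-3,5-dimethoxybenzoate | COCOc1c(OC)cc(cc1OC)C(=O)COc1c(OC)cc(cc1OC)C(=O)OC(C)(C)C | intermediate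
10 | ethyl formate | CCOC=O | starting material
11 | potassium 2-[4-(tert-butoxycarbonyl)-2,6-dimethoxyphenoxy]-3-[3,5-dimethoxy-4-(methoxymethoxy)phenyl]-3-oxoprop-1-en-1-olate (formed in step 5 and protonated on work-up) | COCOc1c(OC)cc(cc1OC)C(=O)C(=C[O-])Oc1c(OC)cc(cc1OC)C(=O)OC(C)(C)C.[K+] | intermediate
12 | racemic tert-butyl 4-({1-[3,5-dimethoxy-4-(methoxymethoxy)phenyl]-1,3-dioxopropan-2-yl}oxy)-3,5-dimethoxybenzoate (mainly enol) | COCOc1c(OC)cc(cc1OC)C(=O)C(C=O)Oc1c(OC)cc(cc1OC)C(=O)OC(C)(C)C | intermediate
13 | racemic 4-{[1-(4-hydroxy-3,5-dimethoxyphenyl)-1,3-dioxopropan-2-yl]oxy}-3,5-dimethoxybenzoic acid (racemising keto aldehyde, mainly enol) | COc1cc(C(=O)C(C=O)Oc2c(OC)cc(C(=O)O)cc2OC)cc(OC)c1O | intermediate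
14 | 4-{[(2R)-3-hydroxy-1-(4-hydroxy-3,5-dimethoxyphenyl)-1-oxopropan-2-yl]oxy}-3,5-dimethoxybenzoic acid | COc1cc(C(=O)[C@@H](CO)Oc2c(OC)cc(C(=O)O)cc2OC)cc(OC)c1O | target

**Step count and risks**

Total step count: 7. Longest linear sequence: 6 steps (steps 1, 2, 4, 5, 6 and 7 from syringic acid); the ring-A branch (step 3) joins at step 4.

Steps most likely to fail:

Step 7 (proposed new method). No enzyme of the panel may accept the largely enolised, polyanionic substrate or tell its enantiomers apart. The formyl group may also be lost slowly by hydrolysis in the buffer, or the ketone may be reduced as well. The fallback uses known chemistry only, sets out from 9 and returns at 14. K2CO3-catalysed aldol addition of 9 to aqueous formaldehyde in EtOH at room temperature, the usual way to the γ-hydroxymethyl group of β-aryl ether ketones, should give racemic tert-butyl 4-({3-hydroxy-1-[3,5-dimethoxy-4-(methoxymethoxy)phenyl]-1-oxopropan-2-yl}oxy)-3,5-dimethoxybenzoate F1. TFA/CH2Cl2/H2O would then remove both protecting groups to give racemic 4-{[3-hydroxy-1-(4-hydroxy-3,5-dimethoxyphenyl)-1-oxopropan-2-yl]oxy}-3,5-dimethoxybenzoic acid F2. Preparative supercritical-fluid chromatography on an amylose tris(3,5-dimethylphenylcarbamate) phase would separate 14 from 4-{[(2S)-3-hydroxy-1-(4-hydroxy-3,5-dimethoxyphenyl)-1-oxopropan-2-yl]oxy}-3,5-dimethoxybenzoic acid F3, which is set aside.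

Step 6. The formaldehyde released from the acetal may be captured by the enol at C-β (hydroxymethylation), or the acid may promote loss of the formyl group. The fallback changes the order of events so that no formaldehyde is present once the 1,3-dicarbonyl unit exists; it sets out from 9 and returns at 13. Acetal exchange with p-TsOH·H2O (cat.) in MeOH at 40 °C should remove only the aryl MOM group and give tert-butyl 4-[2-(4-hydroxy-3,5-dimethoxyphenyl)-2-oxoethoxy]-3,5-dimethoxybenzoate F4. Formylation with ethyl formate 10 and KOtBu, one equivalent more for the phenol, in the manner of the classical formylation of hydroxylated deoxybenzoins, should give racemic tert-butyl 4-{[1-(4-hydroxy-3,5-dimethoxyphenyl)-1,3-dioxopropan-2-yl]oxy}-3,5-dimethoxybenzoate F5. Anhydrous TFA/CH2Cl2 then cleaves only the tert-butyl ester and gives 13.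

Step 5. Enolisation of the hindered α-aryloxy ketone may be slow, ethoxide may transesterify the tert-butyl ester, or the formyl group may be lost again by retro-Claisen cleavage during work-up. The fallback introduces C-γ as a vinylogous amide under neutral conditions; it sets out from 9 and returns at 12. Condensation with tert-butoxybis(dimethylamino)methane in toluene at 90 °C should give the enaminone tert-butyl 4-({3-(dimethylamino)-1-[3,5-dimethoxy-4-(methoxymethoxy)phenyl]-1-oxoprop-2-en-2-yl}oxy)-3,5-dimethoxybenzoate F6. Brief hydrolysis with cold dilute aqueous HCl in THF, which the MOM acetal and the tert-butyl ester should tolerate, would give 12.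

Further compounds
F1 | step 7 | racemic tert-butyl 4-({3-hydroxy-1-[3,5-dimethoxy-4-(methoxymethoxy)phenyl]-1-oxopropan-2-yl}oxy)-3,5-dimethoxybenzoate | COCOc1c(OC)cc(cc1OC)C(=O)C(CO)Oc1c(OC)cc(cc1OC)C(=O)OC(C)(C)C
F2 | step 7 | racemic 4-{[3-hydroxy-1-(4-hydroxy-3,5-dimethoxyphenyl)-1-oxopropan-2-yl]oxy}-3,5-dimethoxybenzoic acid | COc1cc(C(=O)C(CO)Oc2c(OC)cc(C(=O)O)cc2OC)cc(OC)c1O
F3 | step 7 | 4-{[(2S)-3-hydroxy-1-(4-hydroxy-3,5-dimethoxyphenyl)-1-oxopropan-2-yl]oxy}-3,5-dimethoxybenzoic acid | COc1cc(C(=O)[C@H](CO)Oc2c(OC)cc(C(=O)O)cc2OC)cc(OC)c1O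
F4 | step 6 | tert-butyl 4-[2-(4-hydroxy-3,5-dimethoxyphenyl)-2-oxoethoxy]-3,5-dimethoxybenzoate | COc1cc(cc(OC)c1O)C(=O)COc1c(OC)cc(cc1OC)C(=O)OC(C)(C)C
F5 | step 6 | racemic tert-butyl 4-{[1-(4-hydroxy-3,5-dimethoxyphenyl)-1,3-dioxopropan-2-yl]oxy}-3,5-dimethoxybenzoate | COc1cc(cc(OC)c1O)C(=O)C(C=O)Oc1c(OC)cc(cc1OC)C(=O)OC(C)(C)C
F6 | step 5 | tert-butyl 4-({3-(dimethylamino)-1-[3,5-dimethoxy-4-(methoxymethoxy)phenyl]-1-oxoprop-2-en-2-yl}oxy)-3,5-dimethoxybenzoate | COCOc1c(OC)cc(cc1OC)C(=O)C(=CN(C)C)Oc1c(OC)cc(cc1OC)C(=O)OC(C)(C)C
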